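**Strategy**

The target is cut at the two CH2–aryl bonds that join the C6 and C8 methylenes of ring A to the carbon ortho to the phenolic oxygen of each arm ring. One palladium-catalysed double benzylic Suzuki–Miyaura coupling forms both bonds. It exploits the fact that each ring A methylene sits between two ring A oxygens (O5/O7 at C6, O7/O1 at C8) and para to the third, so its C–OAc bond ionises readily on Pd(0), while boron dictates the site on the arm ring. The electrophile is the triacetate of 6,8-bis(hydroxymethyl)-(2S)-pinostrobin, made in two steps from (2S)-pinostrobin, which supplies C2; the nucleophile is a dibenzyl-protected arm boronic acid.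

Key step: step 7

Assumption: the target is taken exactly as drawn in the SMILES, that is the (2S)-flavanone with a methyl ether at O7 and a free, chelated hydroxyl at C5, and (2S)-pinostrobin is taken to be available in enantiopure form.

Structure check: C2 is S in 1 and in the target (O1 > C1' > C3 > H); each arm ring is bonded through the carbon ortho to its phenolic oxygen and carries the second benzyl group para to that oxygen.

Design note: O5 stays acetylated through the coupling so that the benzylic acetates cannot collapse to an ortho- or para-quinone methide; the coupling uses fluoride, not carbonate, as activator; the arm is assembled by Grignard addition and ionic hydrogenation so that no palladium chemistry precedes the key step.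

**Route**

Step 1
Reactants: 1 (2S)-pinostrobin; 2 N,N,N',N'-tetramethylmethanediamine [bis(dimethylamino)methane]
Product: 3 (2S)-6,8-bis[(dimethylamino)methyl]-5-hydroxy-7-methoxyflavanone
Conditions: 2 (4 equiv), i-PrOH–1,4-dioxane, 85 °C
Reagents that add atoms: none
Why: Phenolic Mannich reaction: the iminium ion released from the aminal attacks the only two unsubstituted carbons of ring A, C6 (ortho to the C5 hydroxyl) and C8 (para to it), both activated by O5, O7 and O1, while the anhydrous, weakly basic medium and the absence of a 4'-hydroxyl give the C2–O1 bond little opportunity to open, so the S centre should be carried through unchanged.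

Step 2
Reactants: 3 (2S)-6,8-bis[(dimethylamino)methyl]-5-hydroxy-7-methoxyflavanone
Product: 4 (2S)-5-acetoxy-6,8-bis(acetoxymethyl)-7-methoxyflavanone
Conditions: Ac2O (neat), 100 °C
Reagents that add atoms: acetic anhydride, CC(=O)OC(C)=O
Why: Acetolysis of a Mannich base: N-acetylation turns each dimethylamino group into an acylammonium leaving group that the electron-rich ring A expels as N,N-dimethylacetamide (through the ortho-quinone methide at C6 and a benzylic ion pair at C8), acetate captures each methylene, the C5 hydroxyl is acetylated in the same flask, and the acidic medium leaves C2 alone.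

Step 3
Reactants: 5 3-bromo-4-hydroxybenzaldehyde
Product: 6 4-(benzyloxy)-3-bromobenzaldehyde
Conditions: BnBr, K2CO3, DMF, rt
Reagents that add atoms: benzyl bromide, BrCc1ccccc1
Why: Williamson ether synthesis on an acidic para-formyl phenol, which is alkylated cleanly on oxygen under mild carbonate conditions.

Step 4
Reactants: 6 4-(benzyloxy)-3-bromobenzaldehyde; 7 1-(benzyloxy)-2-bromobenzene
Product: 9 [4-(benzyloxy)-3-bromophenyl][2-(benzyloxy)phenyl]methanol (racemate), via 2-(benzyloxy)phenylmagnesium bromide 8 (not isolated)
Conditions: 7, Mg, THF, 40 °C; then 6, THF, 0 °C; aq. NH4Cl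
Reagents that add atoms: none
Why: Grignard addition to an aldehyde: the aryl Grignard reagent adds to the formyl group far faster than it could exchange with the aryl bromide of 6, and the new carbinol centre, formed as a racemate, is removed in step 5.

Step 5
Reactants: 9 [4-(benzyloxy)-3-bromophenyl][2-(benzyloxy)phenyl]methanol
Product: 10 1-(benzyloxy)-4-[2-(benzyloxy)benzyl]-2-bromobenzene
Conditions: Et3SiH, TFA, CH2Cl2, 0 °C
Reagents that add atoms: none
Why: Ionic hydrogenation: acid ionises the carbinol to a diarylmethyl cation stabilised by the para and ortho benzyloxy groups, triethylsilane delivers hydride to it, and aryl benzyl ethers and the aryl bromide are stable to trifluoroacetic acid at 0 °C.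

Step 6
Reactants: 10 1-(benzyloxy)-4-[2-(benzyloxy)benzyl]-2-bromobenzene
Product: 13 {2-(benzyloxy)-5-[2-(benzyloxy)benzyl]phenyl}boronic acid, via aryllithium 11 (not isolated), via lithium aryl(triisopropoxy)borate 12 (not isolated)
Conditions: B(Oi-Pr)3, then n-BuLi, THF–toluene, −78 °C to rt; 1 M HCl
Reagents that add atoms: triisopropyl borate, CC(C)OB(OC(C)C)OC(C)C; water, O
Why: Bromine–lithium exchange with in situ borate trapping: n-butyllithium exchanges with the aryl bromide faster than it attacks the hindered borate, the aryllithium is captured at once (leaving no time for lithium to migrate to a benzylic position of the ether groups), and mild acid hydrolysis releases the boronic acid with boron ortho to the benzyloxy group.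

Step 7
Reactants: 4 (2S)-5-acetoxy-6,8-bis(acetoxymethyl)-7-methoxyflavanone; 13 {2-(benzyloxy)-5-[2-(benzyloxy)benzyl]phenyl}boronic acid (two equivalents react, 3 equiv used)
Product: 14 (2S)-5-acetoxy-6,8-bis{2-(benzyloxy)-5-[2-(benzyloxy)benzyl]benzyl}-7-methoxyflavanone
Conditions: [Pd(η3-C3H5)(cod)]BF4 (10 mol %), 1,5-bis(diphenylphosphino)pentane (DPPPent, 11 mol %), KF, t-AmOH, 70 °C, degassed
Reagents that add atoms: none
Why: Pd(0)–DPPPent adds oxidatively to each benzylic C–OAc bond of 4, helped by hydrogen bonding of the tertiary alcohol to the departing acetate and by the donor oxygens O5, O7 and O1 around C6 and C8, to give an η3-benzylpalladium(II) acetate; fluoride-activated 13 transmetalates its aryl group and reductive elimination forms the CH2–C(aryl) bond, once at the C6 methylene and once at the C8 methylene. The closest known reaction type is the palladium/bisphosphine-catalysed Suzuki–Miyaura coupling of primary benzylic acetates (and carbonates) with arylboronic acids to diarylmethanes. No ring is closed and no stereocentre is created, so there is no mode of closure or controlling element to specify, and C2 is a spectator. Site selectivity on the arm ring is required and is fixed by boron, which sits ortho to the benzyloxy group, so only that carbon is benzylated. Chemoselectivity for the two benzylic acetates over the C5 aryl acetate, the benzyl aryl ethers and the C2–O1 bond follows because only the former ionise on Pd(0), and the C5 acetate keeps the phenol masked so that neither an ortho-quinone methide (C6) nor a para-quinone methide (C8) can form. Potassium fluoride in a hindered alcohol, used in place of carbonate or hydroxide, keeps the medium close to neutral, which should preserve the C5 acetate and prevent E1cB opening of the pyranone ring and hence racemisation at C2.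

Step 8
Reactants: 14 (2S)-5-acetoxy-6,8-bis{2-(benzyloxy)-5-[2-(benzyloxy)benzyl]benzyl}-7-methoxyflavanone
Product: 16 (2S)-5-hydroxy-6,8-bis[2-hydroxy-5-(2-hydroxybenzyl)benzyl]-7-methoxyflavanone (target), via 5-O-acetyl tetraphenol 15 (not isolated)
Conditions: H2 (1 atm), 10% Pd/C, EtOAc–MeOH, rt; filter; HCl (0.5 M in MeOH), rt
Reagents that add atoms: none
Why: Catalytic hydrogenolysis removes the four aryl benzyl ethers under neutral conditions that should leave the C4 ketone, the diarylmethane bonds and the C2–O1 bond intact at 1 atm and room temperature, and acid-catalysed transesterification with methanol then cleaves the C5 acetate, which is activated by the peri carbonyl; no base is present at either stage, so C2 stays S.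

**Compound list**

1 | (2S)-pinostrobin [(2S)-5-hydroxy-7-methoxyflavanone] | COc1cc(O)c2c(c1)O[C@H](c1ccccc1)CC2=O | starting material
2 | N,N,N',N'-tetramethylmethanediamine | CN(C)CN(C)C | starting material
3 | (2S)-6,8-bis[(dimethylamino)methyl]-5-hydroxy-7-methoxyflavanone | COc1c(CN(C)C)c(O)c2c(c1CN(C)C)O[C@H](c1ccccc1)CC2=O | intermediate
4 | (2S)-5-acetoxy-6,8-bis(acetoxymethyl)-7-methoxyflavanone | COc1c(COC(C)=O)c(OC(C)=O)c2c(c1COC(C)=O)O[C@H](c1ccccc1)CC2=O | intermediate
5 | 3-bromo-4-hydroxybenzaldehyde | O=Cc1ccc(O)c(Br)c1 | starting material
6 | 4-(benzyloxy)-3-bromobenzaldehyde | O=Cc1ccc(OCc2ccccc2)c(Br)c1 | intermediate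
7 | 1-(benzyloxy)-2-bromobenzene | Brc1ccccc1OCc1ccccc1 | starting material
8 | 2-(benzyloxy)phenylmagnesium bromide | Br[Mg]c1ccccc1OCc1ccccc1 | intermediate
9 | [4-(benzyloxy)-3-bromophenyl][2-(benzyloxy)phenyl]methanol (racemate) | OC(c1ccc(OCc2ccccc2)c(Br)c1)c1ccccc1OCc1ccccc1 | intermediate
10 | 1-(benzyloxy)-4-[2-(benzyloxy)benzyl]-2-bromobenzene | Brc1cc(Cc2ccccc2OCc2ccccc2)ccc1OCc1ccccc1 | intermediate
11 | {2-(benzyloxy)-5-[2-(benzyloxy)benzyl]phenyl}lithium | [Li]c1cc(Cc2ccccc2OCc2ccccc2)ccc1OCc1ccccc1 | intermediate
12 | lithium {2-(benzyloxy)-5-[2-(benzyloxy)benzyl]phenyl}tri(propan-2-yloxy)borate | [Li+].CC(C)O[B-](OC(C)C)(OC(C)C)c1cc(Cc2ccccc2OCc2ccccc2)ccc1OCc1ccccc1 | intermediate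
13 | {2-(benzyloxy)-5-[2-(benzyloxy)benzyl]phenyl}boronic acid | OB(O)c1cc(Cc2ccccc2OCc2ccccc2)ccc1OCc1ccccc1 | intermediate
14 | (2S)-5-acetoxy-6,8-bis{2-(benzyloxy)-5-[2-(benzyloxy)benzyl]benzyl}-7-methoxyflavanone | COc1c(Cc2cc(Cc3ccccc3OCc3ccccc3)ccc2OCc2ccccc2)c(OC(C)=O)c2c(c1Cc1cc(Cc3ccccc3OCc3ccccc3)ccc1OCc1ccccc1)O[C@H](c1ccccc1)CC2=O | intermediate
15 | (2S)-5-acetoxy-6,8-bis[2-hydroxy-5-(2-hydroxybenzyl)benzyl]-7-methoxyflavanone | COc1c(Cc2cc(Cc3ccccc3O)ccc2O)c(OC(C)=O)c2c(c1Cc1cc(Cc3ccccc3O)ccc1O)O[C@H](c1ccccc1)CC2=O | intermediate
16 | (2S)-5-hydroxy-6,8-bis[2-hydroxy-5-(2-hydroxybenzyl)benzyl]-7-methoxyflavanone | COc1c(Cc2cc(Cc3ccccc3O)ccc2O)c(O)c2c(c1Cc1cc(Cc3ccccc3O)ccc1O)O[C@H](c1ccccc1)CC2=O | target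

**Step count**

Total step count: 8. Longest linear sequence: 6 steps (steps 3, 4, 5, 6, 7, 8). The only stereocentre, C2, comes from 1 and is not touched by any step.

**Steps most likely to fail**

Step 7. The coupling may stall after the first arylation because the second site is hindered. The benzylic acetates may be solvolysed by the alcohol, or the C5 acetate may be lost early with quinone methide formation. The boronic acid may protodeboronate, or C2 may erode if the medium turns basic. The fallback is a base-free Negishi coupling that forms the same two bonds. Setting out from 4, HBr in AcOH (CH2Cl2, 0 °C) should exchange the two benzylic acetates for bromides and leave the aryl acetate, giving (2S)-5-acetoxy-6,8-bis(bromomethyl)-7-methoxyflavanone F1. Setting out from 10, n-BuLi (THF, −78 °C, through 11) followed by ZnCl2 should give {2-(benzyloxy)-5-[2-(benzyloxy)benzyl]phenyl}zinc chloride F2. Pd(PPh3)4-catalysed coupling of F1 with F2 (THF, rt) tolerates the ketone and the aryl acetate and returns to the route at 14.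

Step 1. The second aminomethylation may remain incomplete, aminomethylation may compete at C3, or reversible opening of the pyranone ring may erode the configuration at C2. The fallback works in acid, where E1cB ring opening cannot occur. Setting out from 1, Blanc chloromethylation (paraformaldehyde, HCl gas, AcOH, 40 °C) should give (2S)-6,8-bis(chloromethyl)-5-hydroxy-7-methoxyflavanone F3. NaOAc in AcOH–Ac2O (60 °C) then exchanges both chlorides for acetate and acetylates O5, which returns to the route at 4 and replaces steps 1 and 2.

Step 2. Exchange of the amine at C8, which has no ortho hydroxyl to assist, may be incomplete, or enol acetylation at C4 may set in at the temperature required. The fallback separates activation from substitution. Setting out from 3, exhaustive N-methylation (MeI, acetone, rt) should give (2S)-5-hydroxy-7-methoxy-6,8-bis[(trimethylammonio)methyl]flavanone diiodide F4. Its trimethylammonium groups are displaced by acetate at 60 °C (NaOAc, AcOH–Ac2O) with acetylation of O5 in the same flask, which returns to the route at 4.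

**Further compounds**

F1 | step 7 | (2S)-5-acetoxy-6,8-bis(bromomethyl)-7-methoxyflavanone | COc1c(CBr)c(OC(C)=O)c2c(c1CBr)O[C@H](c1ccccc1)CC2=O
F2 | step 7 | {2-(benzyloxy)-5-[2-(benzyloxy)benzyl]phenyl}zinc chloride | Cl[Zn]c1cc(Cc2ccccc2OCc2ccccc2)ccc1OCc1ccccc1
F3 | step 1 | (2S)-6,8-bis(chloromethyl)-5-hydroxy-7-methoxyflavanone | COc1c(CCl)c(O)c2c(c1CCl)O[C@H](c1ccccc1)CC2=O
F4 | step 2 | (2S)-5-hydroxy-7-methoxy-6,8-bis[(trimethylammonio)methyl]flavanone diiodide | COc1c(C[N+](C)(C)C)c(O)c2c(c1C[N+](C)(C)C)O[C@H](c1ccccc1)CC2=O.[I-].[I-]
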